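**Plan**
- The side chain is numbered C1' (benzylic) to C17' (methyl). The (S)-carbinol C16' lies two carbons from methylene C14', so C15'–C17' with the oxygen map onto (S)-propylene oxide and C14' onto a dithiane carbon. The benzene ring is a spectator that carries two masked phenols.
- Retrosynthesis: the phenols and the C16' hydroxyl are unmasked last (benzyl and silyl ethers), C14' is returned to a 1,3-dithiane, then C14'–C15' and C13'–C14' are cut together, and finally C1'–C2'.
- Forward: a benzylic Grignard reagent is joined to 1,12-dibromododecane (C1'–C2') and the bromide is exchanged for iodide. A 2-silyl-1,3-dithiane is then coupled in one flask with the epoxide (C14'–C15') and, after silicon has moved from carbon to oxygen, with the iodide (C13'–C14').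
- Reductive desulfurisation and one global deprotection finish the chain; no ring is formed at any stage.
- Stereochemistry: C16' is bought as (S)-propylene oxide, which is opened at its CH2, so no bond to C16' is ever broken.

Key step: step 3

Remark: benzyl ethers are chosen for the phenols so that the last step needs no Lewis acid (a boron trihalide could substitute at the C16' carbinol or its silyl ether); 3,5-bis(benzyloxy)benzyl bromide, 2-(tert-butyldimethylsilyl)-1,3-dithiane and (S)-propylene oxide are taken as commercial.

**Route**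

Step 1
Reactants: 1 3,5-bis(benzyloxy)benzyl bromide [1,3-bis(benzyloxy)-5-(bromomethyl)benzene]; 2 1,12-dibromododecane (3 equiv)
Product: 4 1,3-bis(benzyloxy)-5-(13-bromotridecyl)benzene, via benzylic Grignard reagent 3 (not isolated)
Conditions: Mg (activated turnings), 2-MeTHF, 0 °C, slow addition of 1; then 2 (3 equiv), Li2CuCl4 (3 mol %), THF, −10 °C → rt
Reagents that add atoms: none
Why: Insertion of Mg into the benzylic C–Br bond gives Grignard reagent 3, and the Li2CuCl4-catalysed sp3–sp3 cross-coupling of Grignard reagents with primary alkyl bromides (Kochi coupling) then joins C1' to C2', the threefold excess of the symmetrical dibromide favouring mono-substitution and the benzyl ethers being inert to both reagents.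

Step 2
Reactants: 4 1,3-bis(benzyloxy)-5-(13-bromotridecyl)benzene
Product: 5 1,3-bis(benzyloxy)-5-(13-iodotridecyl)benzene
Conditions: NaI (3 equiv), acetone, reflux
Reagents that add atoms: sodium iodide, [Na+].[I-]
Why: Finkelstein halide exchange, driven by precipitation of NaBr from acetone, turns the primary bromide into the more reactive primary iodide needed for clean alkylation of a hindered dithiane anion.

Step 3
Reactants: 6 2-(tert-butyldimethylsilyl)-1,3-dithiane; 7 (S)-propylene oxide [(2S)-2-methyloxirane]; 5 1,3-bis(benzyloxy)-5-(13-iodotridecyl)benzene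
Product: 11 tert-butyl{[(2S)-1-(2-{13-[3,5-bis(benzyloxy)phenyl]tridecyl}-1,3-dithian-2-yl)propan-2-yl]oxy}dimethylsilane, via lithiated silyl dithiane 8 (not isolated), via lithium alkoxide 9 (not isolated), via O-silylated lithiodithiane 10 (not isolated)
Conditions: t-BuLi (slight deficit to 6), Et2O, −78 → −45 °C; 7, Et2O, −78 → −25 °C; then 5, THF–HMPA, −78 → 0 °C; aq. NH4Cl
Reagents that add atoms: none
Why: t-BuLi removes the C2 proton of 6 to give the sulfur- and silicon-stabilised carbanion 8, which opens epoxide 7 by SN2 attack at the unsubstituted CH2 (C14'–C15' bond) and leaves lithium alkoxide 9, a species that keeps its C–Si bond as long as the medium is ether alone. Adding HMPA together with iodide 5 loosens the O–Li ion pair, the alkoxide attacks silicon through a five-membered cyclic silicate (O–C16'–C15'–C14'–Si), and the 1,4-Brook shift moves the silyl group onto oxygen while returning the negative charge to C14' as dithiane anion 10, which the primary iodide then alkylates by SN2 (C13'–C14' bond). The closest known reaction type is the solvent-controlled multicomponent linchpin coupling of 2-silyl-1,3-dithianes (anion relay through a 1,4-Brook rearrangement), combined with the Corey–Seebach alkylation of 2-lithio-1,3-dithianes by primary iodides. No ring is closed and no stereocentre is created: C16' keeps the (S) configuration of 7 because none of its bonds is broken. The step needs regioselective epoxide opening, secured by the steric preference of the bulky anion for the terminal carbon, and a fixed order of the two C–C bond formations, secured by withholding HMPA and the iodide until 7 is consumed. The slight deficit of t-BuLi leaves no free alkyllithium to undergo lithium–iodine exchange with 5 or to metalate the benzyl ether groups.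

Step 4
Reactants: 11 tert-butyl{[(2S)-1-(2-{13-[3,5-bis(benzyloxy)phenyl]tridecyl}-1,3-dithian-2-yl)propan-2-yl]oxy}dimethylsilane
Product: 12 {[(2S)-17-[3,5-bis(benzyloxy)phenyl]heptadecan-2-yl]oxy}(tert-butyl)dimethylsilane
Conditions: NiCl2·6H2O (excess), NaBH4 (excess), MeOH–THF, 0 °C → rt
Reagents that add atoms: none
Why: Nickel boride (Ni2B) formed in the flask from NiCl2·6H2O and NaBH4 hydrogenolyses both C–S bonds of the dithioketal (reductive desulfurisation on a nickel surface) to leave the C14' methylene, while the silyl ether, the remote stereocentre and the arene are untouched under these mildly basic conditions, and any benzyl group lost here would be removed in step 5 anyway.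

Step 5
Reactants: 12 {[(2S)-17-[3,5-bis(benzyloxy)phenyl]heptadecan-2-yl]oxy}(tert-butyl)dimethylsilane
Product: 13 hansfordiol A [5-[(16S)-16-hydroxyheptadecyl]benzene-1,3-diol]
Conditions: H2 (1 atm), Pd/C, HCl (cat.), MeOH–THF, rt
Reagents that add atoms: none
Why: Hydrogenolysis of the two aryl benzyl ethers over Pd/C runs alongside acid-catalysed methanolysis of the secondary silyl ether, both standard deprotections that cleave only O–CH2Ph and O–Si bonds, so the C16'–O bond and its (S) configuration stay intact.

**Compound list**

1 | 3,5-bis(benzyloxy)benzyl bromide [1,3-bis(benzyloxy)-5-(bromomethyl)benzene] | BrCc1cc(OCc2ccccc2)cc(OCc2ccccc2)c1 | starting material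
2 | 1,12-dibromododecane | BrCCCCCCCCCCCCBr | starting material
3 | [3,5-bis(benzyloxy)benzyl]magnesium bromide | Br[Mg]Cc1cc(OCc2ccccc2)cc(OCc2ccccc2)c1 | intermediate
4 | 1,3-bis(benzyloxy)-5-(13-bromotridecyl)benzene | BrCCCCCCCCCCCCCc1cc(OCc2ccccc2)cc(OCc2ccccc2)c1 | intermediate
5 | 1,3-bis(benzyloxy)-5-(13-iodotridecyl)benzene | ICCCCCCCCCCCCCc1cc(OCc2ccccc2)cc(OCc2ccccc2)c1 | intermediate
6 | 2-(tert-butyldimethylsilyl)-1,3-dithiane | CC(C)(C)[Si](C)(C)C1SCCCS1 | starting material
7 | (S)-propylene oxide [(2S)-2-methyloxirane] | C[C@H]1CO1 | starting material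
8 | [2-(tert-butyldimethylsilyl)-1,3-dithian-2-yl]lithium | [Li]C1(SCCCS1)[Si](C)(C)C(C)(C)C | intermediate
9 | lithium (2S)-1-[2-(tert-butyldimethylsilyl)-1,3-dithian-2-yl]propan-2-olate | C[C@H](O[Li])CC1(SCCCS1)[Si](C)(C)C(C)(C)C | intermediate
10 | {2-[(2S)-2-{[tert-butyl(dimethyl)silyl]oxy}propyl]-1,3-dithian-2-yl}lithium | C[C@H](O[Si](C)(C)C(C)(C)C)CC1([Li])SCCCS1 | intermediate
11 | tert-butyl{[(2S)-1-(2-{13-[3,5-bis(benzyloxy)phenyl]tridecyl}-1,3-dithian-2-yl)propan-2-yl]oxy}dimethylsilane | C[C@H](O[Si](C)(C)C(C)(C)C)CC1(SCCCS1)CCCCCCCCCCCCCc1cc(OCc2ccccc2)cc(OCc2ccccc2)c1 | intermediate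
12 | {[(2S)-17-[3,5-bis(benzyloxy)phenyl]heptadecan-2-yl]oxy}(tert-butyl)dimethylsilane | C[C@H](O[Si](C)(C)C(C)(C)C)CCCCCCCCCCCCCCCc1cc(OCc2ccccc2)cc(OCc2ccccc2)c1 | intermediate
13 | hansfordiol A, 5-[(16S)-16-hydroxyheptadecyl]benzene-1,3-diol | C[C@H](O)CCCCCCCCCCCCCCCc1cc(O)cc(O)c1 | target

**Step count**

Total steps: 5. Longest linear sequence: 5 steps (1 → 4 → 5 → 11 → 12 → 13); 6 and 7 are purchased and enter at step 3.

**Steps most likely to fail**

Step 3. The relay may break down through incomplete migration of silicon from carbon to oxygen, through protonation of the relayed carbanion before it meets the iodide, or through base-induced elimination of the iodide. The fallback forms the same bonds in separate operations and generates the second anion by direct deprotonation instead of silyl migration. Setting out from 7, commercial 1,3-dithiane is lithiated (n-BuLi, THF, −30 °C) to 2-lithio-1,3-dithiane F1, which opens 7 at its CH2 to give (2S)-1-(1,3-dithian-2-yl)propan-2-ol F2. Silylation (TBSCl, imidazole, DMF) gives tert-butyl{[(2S)-1-(1,3-dithian-2-yl)propan-2-yl]oxy}dimethylsilane F3. Deprotonation of F3 with t-BuLi in THF–HMPA at −78 °C produces anion 10 directly, and addition of iodide 5 brings the route back at 11.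

Step 1. Wurtz-type homocoupling during formation of the electron-rich benzylic Grignard reagent and double substitution of the dibromide may both consume material. The fallback reverses the polarity of the C1'–C2' coupling and removes the statistical element. Setting out from 1, commercial 12-bromododecan-1-ol is protected (3,4-dihydro-2H-pyran, pyridinium p-toluenesulfonate, CH2Cl2) as 2-[(12-bromododecyl)oxy]oxane F4. It is converted with Mg in THF into [12-(oxan-2-yloxy)dodecyl]magnesium bromide F5 and coupled with benzylic bromide 1 under Li2CuCl4 catalysis to 2-({13-[3,5-bis(benzyloxy)phenyl]tridecyl}oxy)oxane F6. Methanolysis (pyridinium p-toluenesulfonate, MeOH) gives 13-[3,5-bis(benzyloxy)phenyl]tridecan-1-ol F7, and I2, PPh3 and imidazole in CH2Cl2 convert it into iodide 5, where the route is rejoined without step 2.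

Step 4. Hydrogenolysis of the two C–S bonds may stall at sulfur-containing intermediates, benzyl groups may be shed unevenly on the nickel surface, and sulfur residues may be carried on and poison the palladium of step 5. The fallback removes sulfur by hydrolysis and deoxygenates C14' instead. Setting out from 11, MeI and CaCO3 in MeCN–H2O unmask the ketone (2S)-17-[3,5-bis(benzyloxy)phenyl]-2-{[tert-butyl(dimethyl)silyl]oxy}heptadecan-4-one F8. Condensation with p-toluenesulfonohydrazide in EtOH gives N'-[(2S)-17-[3,5-bis(benzyloxy)phenyl]-2-{[tert-butyl(dimethyl)silyl]oxy}heptadecan-4-ylidene]-4-methylbenzenesulfonohydrazide F9. Reduction with catecholborane in CHCl3 followed by NaOAc·3H2O at reflux delivers the methylene compound and rejoins the route at 12.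

**Further compounds**

F1 | step 3 | 2-lithio-1,3-dithiane | [Li]C1SCCCS1
F2 | step 3 | (2S)-1-(1,3-dithian-2-yl)propan-2-ol | C[C@H](O)CC1SCCCS1
F3 | step 3 | tert-butyl{[(2S)-1-(1,3-dithian-2-yl)propan-2-yl]oxy}dimethylsilane | C[C@H](O[Si](C)(C)C(C)(C)C)CC1SCCCS1
F4 | step 1 | 2-[(12-bromododecyl)oxy]oxane | BrCCCCCCCCCCCCOC1CCCCO1
F5 | step 1 | [12-(oxan-2-yloxy)dodecyl]magnesium bromide | Br[Mg]CCCCCCCCCCCCOC1CCCCO1
F6 | step 1 | 2-({13-[3,5-bis(benzyloxy)phenyl]tridecyl}oxy)oxane | O(CCCCCCCCCCCCCc1cc(OCc2ccccc2)cc(OCc2ccccc2)c1)C1CCCCO1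
F7 | step 1 | 13-[3,5-bis(benzyloxy)phenyl]tridecan-1-ol | OCCCCCCCCCCCCCc1cc(OCc2ccccc2)cc(OCc2ccccc2)c1
F8 | step 4 | (2S)-17-[3,5-bis(benzyloxy)phenyl]-2-{[tert-butyl(dimethyl)silyl]oxy}heptadecan-4-one | C[C@H](O[Si](C)(C)C(C)(C)C)CC(=O)CCCCCCCCCCCCCc1cc(OCc2ccccc2)cc(OCc2ccccc2)c1
F9 | step 4 | N'-[(2S)-17-[3,5-bis(benzyloxy)phenyl]-2-{[tert-butyl(dimethyl)silyl]oxy}heptadecan-4-ylidene]-4-methylbenzenesulfonohydrazide | C[C@H](O[Si](C)(C)C(C)(C)C)CC(=NNS(=O)(=O)c1ccc(C)cc1)CCCCCCCCCCCCCc1cc(OCc2ccccc2)cc(OCc2ccccc2)c1
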